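## Retrosynthetic overview

1. The only ring, the 5,6-dihydro-2H-pyran-2-one, is formed last and as the polyketide pathway is presumed to form it: C5–OH of an open, unprotected chain acylates the C1 ester (thioesterase-like), then the C3 hydroxyl is lost (dehydratase-like). C5 is set just before, in the same flask, by hydroxyl-directed (ketoreductase-like) reduction of the open-chain 3,5-diketo ester.
2. C4–C5: Claisen condensation of the C16 triol ester with the dilithium dianion of methyl acetoacetate (C1–C4).
3. C7 and C9: relay 1,3-anti reduction of the C16 hydroxy diketo ester. C8–C9: Claisen condensation of the C12 hydroxy ester with the sodium lithium dianion of methyl acetoacetate (C5–C8).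
4. C11: Noyori hydrogenation of methyl 3-oxododecanoate (C9–C20).
5. Skeleton = one C12 keto ester + two C4 acetoacetate units; no protecting groups. The target is the all-anti 5,7,9,11-tetraol pattern.

Assumption: methyl 3-oxododecanoate (1) is bought as a catalogue β-keto ester; chain atoms are numbered C1–C20 from the lactone carbonyl (C5 = ring carbinol; C7, C9, C11 = side-chain carbinols).

## Route

Step 1
Reactants: 1 methyl 3-oxododecanoate
Product: 2 methyl (3S)-3-hydroxydodecanoate
Conditions: H2 (4 atm), RuCl2[(S)-BINAP] (0.1 mol %), MeOH, 100 °C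
Reagents that add atoms: none
Why: Noyori asymmetric hydrogenation of a β-keto ester; the ester-chelated ketone is reduced on the face dictated by (S)-BINAP, giving the (S)-carbinol (C11 of the target), typically in ≥98% ee.

Step 2
Reactants: 2 methyl (3S)-3-hydroxydodecanoate; 3 methyl acetoacetate
Product: 5 methyl (7S)-7-hydroxy-3,5-dioxohexadecanoate, via sodium lithium dianion 4 (not isolated)
Conditions: 3 (3.3 equiv), NaH (3.3 equiv), THF, 0 °C; n-BuLi (3.3 equiv), 0 °C; then 2, −40 → 0 °C; cold aq. HCl to pH 4
Reagents that add atoms: none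
Why: Claisen condensation (Weiler acylation of a β-keto ester dianion, here the amine-free dianion made with NaH then n-BuLi): the lithium-bearing γ-carbanion of one equivalent of 4 turns the hydroxyl into an alkoxide that cannot β-eliminate, the γ-carbanion of the next adds to the ester, methoxide leaves and the product rests as its dienolate; no stereocentre is formed or touched.

Step 3
Reactants: 5 methyl (7S)-7-hydroxy-3,5-dioxohexadecanoate
Product: 7 methyl (3S,5R,7S)-3,5,7-trihydroxyhexadecanoate, via keto diol ester 6 (not isolated)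
Conditions: Me4NBH(OAc)3 (6 equiv), MeCN–AcOH (1:1), −30 → 0 °C; then MeOH, evaporate (×3); silica filtration
Reagents that add atoms: none
Why: Proposed new method: Evans–Saksena reduction run twice as a relay — the C7–OH (ester numbering) exchanges for acetate on boron and delivers hydride through a chair six-membered transition state to the C5 carbonyl of the keto tautomer (5,7-anti, giving 6), then the new C5–OH does the same to the C3 keto ester carbonyl (3,5-anti), while the free reagent leaves unassisted or enolised carbonyls alone in cold AcOH; closest known reaction: Me4NBH(OAc)3 reduction of δ-hydroxy-β-keto esters to anti-3,5-diols.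

Step 4
Reactants: 7 methyl (3S,5R,7S)-3,5,7-trihydroxyhexadecanoate; 3 methyl acetoacetate
Product: 9 methyl (7S,9R,11S)-7,9,11-trihydroxy-3,5-dioxoicosanoate, via dilithium dianion 8 (not isolated)
Conditions: 3 (6 equiv), LiN(i-Pr)2 (12 equiv), THF, 0 °C; then 7, −40 → 0 °C; cold aq. HCl to pH 4
Reagents that add atoms: none
Why: Claisen condensation of the tri-alkoxide of 7 with the all-lithium dianion 8, made with LiN(i-Pr)2 so that all three alkoxides are tightly bound lithium alkoxides that resist β-elimination and retro-aldol at ≤0 °C (three equivalents of 8 serve as base), of the type used on unprotected β-hydroxy esters with lithium ester enolates; the three carbinol centres are not enolisable and stay intact.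

Step 5
Reactants: 9 methyl (7S,9R,11S)-7,9,11-trihydroxy-3,5-dioxoicosanoate
Product: 13 (6S)-6-[(2S,4R,6S)-2,4,6-trihydroxypentadecyl]-5,6-dihydro-2H-pyran-2-one, via keto tetrol ester 10 (not isolated), via pentol ester 11 (not isolated), via hydroxy lactone 12 (not isolated)
Conditions: Me4NBH(OAc)3 (6 equiv), MeCN–AcOH (1:1), −30 → 0 °C; then MeOH, evaporate (×3); then TsOH·H2O (6.5 equiv, 0.5 equiv beyond the acetate left in the flask), PhMe, 90 °C
Reagents that add atoms: none
Why: Proposed new method: one-flask ketoreduction/lactonisation/dehydration on the unprotected chain — C7–OH-directed hydride delivery sets C5 anti (C5–OH then directs reduction of C3, whose configuration is lost later), acid lets C5–OH acylate C1 because only this hydroxyl gives a six-membered ring (C7–OH would give an eight-membered one), and the β-hydroxy lactone loses water into conjugation, the 5,7-anti product being shielded from bridging oxa-Michael addition of C7–OH, which would need a triaxial chair; closest known reactions: Evans–Saksena reduction and TsOH-mediated lactonisation–dehydration of 3,5-dihydroxy esters to 5,6-dihydro-2H-pyran-2-ones.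

## Compound list

1 | methyl 3-oxododecanoate | CCCCCCCCCC(=O)CC(=O)OC | starting material
2 | methyl (3S)-3-hydroxydodecanoate | CCCCCCCCC[C@H](O)CC(=O)OC | intermediate
3 | methyl acetoacetate (methyl 3-oxobutanoate) | CC(=O)CC(=O)OC | starting material
4 | sodium lithium dianion of methyl acetoacetate (lithium sodium 1-methoxybuta-1,3-diene-1,3-diolate) | [Na+].[Li+].C=C([O-])C=C([O-])OC | intermediate
5 | methyl (7S)-7-hydroxy-3,5-dioxohexadecanoate | CCCCCCCCC[C@H](O)CC(=O)CC(=O)CC(=O)OC | intermediate
6 | methyl (5R,7S)-5,7-dihydroxy-3-oxohexadecanoate | CCCCCCCCC[C@H](O)C[C@@H](O)CC(=O)CC(=O)OC | intermediate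
7 | methyl (3S,5R,7S)-3,5,7-trihydroxyhexadecanoate | CCCCCCCCC[C@H](O)C[C@@H](O)C[C@H](O)CC(=O)OC | intermediate
8 | dilithium dianion of methyl acetoacetate (dilithium 1-methoxybuta-1,3-diene-1,3-diolate) | [Li+].[Li+].C=C([O-])C=C([O-])OC | intermediate
9 | methyl (7S,9R,11S)-7,9,11-trihydroxy-3,5-dioxoicosanoate | CCCCCCCCC[C@H](O)C[C@@H](O)C[C@H](O)CC(=O)CC(=O)CC(=O)OC | intermediate
10 | methyl (5R,7S,9R,11S)-5,7,9,11-tetrahydroxy-3-oxoicosanoate | CCCCCCCCC[C@H](O)C[C@@H](O)C[C@H](O)C[C@@H](O)CC(=O)CC(=O)OC | intermediate
11 | methyl (3S,5R,7S,9R,11S)-3,5,7,9,11-pentahydroxyicosanoate | CCCCCCCCC[C@H](O)C[C@@H](O)C[C@H](O)C[C@@H](O)C[C@H](O)CC(=O)OC | intermediate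
12 | (4S,6R)-4-hydroxy-6-[(2S,4R,6S)-2,4,6-trihydroxypentadecyl]oxan-2-one | CCCCCCCCC[C@H](O)C[C@@H](O)C[C@H](O)C[C@@H]1C[C@H](O)CC(=O)O1 | intermediate
13 | (6S)-6-[(2S,4R,6S)-2,4,6-trihydroxypentadecyl]-5,6-dihydro-2H-pyran-2-one | CCCCCCCCC[C@H](O)C[C@@H](O)C[C@H](O)C[C@@H]1CC=CC(=O)O1 | target

## Step count and risk

Total steps: 5. Longest linear sequence: 5 (1 → 2 → 5 → 7 → 9 → 13).

Stereocentres: C11 in step 1 (catalyst), C9 and C7 in step 3 (relay from C11), C5 in step 5 (from C7). None is α to a carbonyl afterwards, so none can epimerise.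

The three steps most likely to fail:

Step 5 is the most likely to fail. The dehydration stage has to single out the lactone β-hydroxyl among four secondary hydroxyls using acid alone. If it is sluggish or unclean, the fallback sets out from 11, isolated after the reduction stage by methanol evaporation and silica filtration, and comes back at 13. Compound 11 is closed to 12 without dehydration (TsOH·H2O 5 mol %, CH2Cl2, 20 °C). Peracetylation (Ac2O, pyridine, DMAP) gives the tetraacetate of 12 F8. DBU (CH2Cl2, 0 °C) removes only the acetoxy group β to the lactone carbonyl by E1cB elimination, giving the triacetate of 13 F9. Acid methanolysis (HCl, MeOH, 0 → 20 °C) strips the three remaining acetates to give 13. If the fault lies in the reduction stage instead (first hydride misdirected on the enolised diketone), the fallback given under step 4 enters at 10 and avoids the diketone.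

Step 4 is the next most likely to fail. The tri-lithium alkoxide of 7 may be too insoluble or too unreactive towards the dianion. The fallback sets out from 7 and comes back at 10, replacing the Claisen condensation by an aldol addition. Silylation (TBSOTf, 2,6-lutidine, CH2Cl2) gives the 3,5,7-tris-O-(tert-butyldimethylsilyl) ether of 7 F5. Reduction with i-Bu2AlH (CH2Cl2, −78 °C) gives (3S,5R,7S)-3,5,7-tris(tert-butyldimethylsilyloxy)hexadecanal F6. Mukaiyama aldol addition of 1-methoxy-1,3-bis(trimethylsilyloxy)buta-1,3-diene (BF3·OEt2, CH2Cl2, −78 °C; 1,3-anti induction from the β-silyloxy group) gives the 7,9,11-tris-O-(tert-butyldimethylsilyl) ether of 10 F7. HF·pyridine (THF) releases 10, which is put through step 5 as written; its reduction stage then meets an ordinary δ-hydroxy-β-keto ester.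

Step 3 is the third. The enolised diketone may bind boron itself or cyclodehydrate to a dihydropyranone, eroding the relay. The fallback sets out from 2 and comes back at 7; it also bypasses step 2. Silylation (TBSCl, imidazole, DMF) gives the tert-butyldimethylsilyl ether of 2 F1. Reduction with i-Bu2AlH (CH2Cl2, −78 °C) gives (3S)-3-(tert-butyldimethylsilyloxy)dodecanal F2. The same Mukaiyama aldol addition (BF3·OEt2, −78 °C, 1,3-anti) gives the 7-O-(tert-butyldimethylsilyl) ether of 6 F3. A single Evans–Saksena reduction (Me4NBH(OAc)3, MeCN–AcOH, −30 °C) gives the 7-O-(tert-butyldimethylsilyl) ether of 7 F4. HF·pyridine then gives 7.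

## Further compounds

F1 | step 3 | tert-butyldimethylsilyl ether of 2 (methyl (3S)-3-(tert-butyldimethylsilyloxy)dodecanoate) | CCCCCCCCC[C@H](O[Si](C)(C)C(C)(C)C)CC(=O)OC
F2 | step 3 | (3S)-3-(tert-butyldimethylsilyloxy)dodecanal | CCCCCCCCC[C@H](O[Si](C)(C)C(C)(C)C)CC=O
F3 | step 3 | 7-O-(tert-butyldimethylsilyl) ether of 6 | CCCCCCCCC[C@H](O[Si](C)(C)C(C)(C)C)C[C@@H](O)CC(=O)CC(=O)OC
F4 | step 3 | 7-O-(tert-butyldimethylsilyl) ether of 7 | CCCCCCCCC[C@H](O[Si](C)(C)C(C)(C)C)C[C@@H](O)C[C@H](O)CC(=O)OC
F5 | step 4 | 3,5,7-tris-O-(tert-butyldimethylsilyl) ether of 7 | CCCCCCCCC[C@H](O[Si](C)(C)C(C)(C)C)C[C@@H](O[Si](C)(C)C(C)(C)C)C[C@H](O[Si](C)(C)C(C)(C)C)CC(=O)OC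
F6 | step 4 | (3S,5R,7S)-3,5,7-tris(tert-butyldimethylsilyloxy)hexadecanal | CCCCCCCCC[C@H](O[Si](C)(C)C(C)(C)C)C[C@@H](O[Si](C)(C)C(C)(C)C)C[C@H](O[Si](C)(C)C(C)(C)C)CC=O
F7 | step 4 | 7,9,11-tris-O-(tert-butyldimethylsilyl) ether of 10 | CCCCCCCCC[C@H](O[Si](C)(C)C(C)(C)C)C[C@@H](O[Si](C)(C)C(C)(C)C)C[C@H](O[Si](C)(C)C(C)(C)C)C[C@@H](O)CC(=O)CC(=O)OC
F8 | step 5 | tetraacetate of 12 | CCCCCCCCC[C@H](OC(C)=O)C[C@@H](OC(C)=O)C[C@H](OC(C)=O)C[C@@H]1C[C@H](OC(C)=O)CC(=O)O1
F9 | step 5 | triacetate of 13 | CCCCCCCCC[C@H](OC(C)=O)C[C@@H](OC(C)=O)C[C@H](OC(C)=O)C[C@@H]1CC=CC(=O)O1
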